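**Plan**
1. Retrosynthetic cuts (ring numbered C1 = carbonyl carbon, C2=C3 the alkene, C4 quaternary, C5 the CH(CH3) carbon): (a) the CH2–C(sp2) bond between the ring's ethylene arm and the side chain; (b) the C3–CH3 bond; (c) the ring bond C4–C5; (d) two further alkyl–alkenyl bonds inside the chain.
2. Enabling feature: C5 is β to the ring ketone C1 through C6 and C4 is γ to it through C2=C3, so the six ring carbons map onto a 3-oxidohexatriene C5=C6–C1(O−)=C2–C3=C4. A temporary oxolane ties the future CH2CH2 arm through oxygen to C3, which locks the C3=C4 geometry and keeps C3 at the ketone oxidation level.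
3. Forward, ring part: lactone 2 and enone 1 give alkylidene oxolane 5; an ion-pair-catalysed 6π electrocyclization closes the only carbocycle (7); silyl iodide-type cleavage opens the oxolane, frees the iodoethyl arm and transposes the enol ether so that methyl can be added at C3 (11).
4. Forward, chain part: side chain 21 is grown on the butenolide by two rounds of alkylzinc coupling and hydrozirconation–iodination, both couplings drawing on one batch of alkylzinc reagent 14; a last Negishi coupling joins 11 and 21.
5. Stereochemistry: the trans ring methyls follow from disrotatory closure of the E-propenyl and ring-locked enol ether termini; the absolute configuration comes from the chiral ammonium counter-ion; both E-alkenes come from syn-hydrozirconation and stereoretentive couplings.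

Key step: step 2

Assumption: one of the two pseudoenantiomeric cinchona salts is taken to deliver the (3aR,4R) series in step 2; a test reaction shows which.

**Step 1**
Reactants: 1 (3E)-pent-3-en-2-one; 2 3-methyloxolan-2-one (α-methyl-γ-butyrolactone, racemic)
Product: 5 (3E)-1-(3-methyloxolan-2-ylidene)pent-3-en-2-one (racemic; enol ether isomers), via lithium dienolate 3 (not isolated), via lactol 4 (not isolated)
Conditions: 1 (2.1 equiv), LDA (2.1 equiv), THF, −78 °C; then 2 (1.0 equiv), −78 → −40 °C; 1 M HCl work-up; then TsOH (5 mol %), 4 Å MS, toluene, 60 °C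
Reagents that add atoms: none
Why: Crossed Claisen-type addition of the kinetic methyl-side enolate of 1 to the lactone carbonyl (the second equivalent of enolate takes up the acidic proton of the adduct) followed by acid-catalysed dehydration of lactol 4 should give the push–pull alkylidene oxolane; no stereocontrol is needed because the ring stereocentre and the enol ether geometry are erased in step 2.

**Step 2**
Reactants: 5 (3E)-1-(3-methyloxolan-2-ylidene)pent-3-en-2-one
Product: 7 (3aR,4R)-3a,4-dimethyl-2,3,3a,4-tetrahydro-1-benzofuran-6(5H)-one, via trienolate 6 (not isolated)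
Conditions: N-(9-anthracenylmethyl)-O-allylcinchonidinium or -cinchoninium bromide (10 mol %, the pseudoenantiomer that furnishes the drawn configuration), CsOH·H2O (30 mol %), toluene/CH2Cl2 7:3, 0.02 M, −40 → −20 °C; aq. NH4Cl
Reagents that add atoms: none
Why: Proposed new method: hydroxide removes the ring C–H of 5 (γ to the ketone through the enol ether), which erases its stereocentre and enol ether geometry and gives the planar 3-oxidohexatriene 6 ion-paired with the cinchona-derived cation; 6 should close by thermal disrotatory 6π electrocyclization between the ring carbon and the propenyl CH, and the resulting dienolate is protonated on the carbon next to the carbonyl to give 7. The closest known reaction types are the oxyanion-accelerated 6π electrocyclization of 3-oxidohexatrienes to cyclohexenones and the ion-pair (phase-transfer) catalysed enantioselective cyclization of delocalised carbanions. The six-membered carbocycle closes in the 6π disrotatory mode (in polar terms a 6-endo-trig vinylogous Michael addition), the oxolane being present beforehand. The relative configuration of C3a and C4 is fixed by orbital symmetry and two locked geometries: the E-propenyl unit holds its CH3 outside, and the oxolane holds its ring CH2 outside and the CH3 inside at the other terminus, so the two outside groups end cis and the two methyl groups trans; the absolute configuration of both centres comes from the chiral cation, which must distinguish the two enantiomeric helical transition states. The step needs closure from the ring-carbon terminus in preference to reaction of the linear dienolate formed reversibly at the propenyl CH3, which is secured because only 6 places a nucleophilic carbon opposite the enone β-carbon; it is stereoconvergent because every isomer of 5 passes through 6.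

**Step 3**
Reactants: 7 (3aR,4R)-3a,4-dimethyl-2,3,3a,4-tetrahydro-1-benzofuran-6(5H)-one
Product: 9 (5R,6R)-3-[(tert-butyldimethylsilyl)oxy]-6-(2-iodoethyl)-5,6-dimethylcyclohex-2-en-1-one, via silyloxy oxocarbenium triflate 8 (not isolated)
Conditions: TBSOTf (1.1 equiv), CH2Cl2, −78 → 0 °C; then Bu4NI (1.5 equiv), 0 °C → rt; non-aqueous work-up, used crude
Reagents that add atoms: tert-butyldimethylsilyl trifluoromethanesulfonate, CC(C)(C)[Si](C)(C)OS(=O)(=O)C(F)(F)F; tetrabutylammonium iodide, CCCC[N+](CCCC)(CCCC)CCCC.[I-]
Why: O-silylation of the vinylogous ester carbonyl gives cation 8, which iodide should dealkylate by SN2 attack at the O–CH2 carbon (the reaction type of silyl iodide cleavage of lactones and ethers); this frees the arm as a primary iodide and moves the enol ether oxygen away from the quaternary carbon, leaving the ketone next to it for step 4, with no stereocentre touched.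

**Step 4**
Reactants: 9 (5R,6R)-3-[(tert-butyldimethylsilyl)oxy]-6-(2-iodoethyl)-5,6-dimethylcyclohex-2-en-1-one
Product: 11 (4R,5R)-4-(2-iodoethyl)-3,4,5-trimethylcyclohex-2-en-1-one, via tertiary carbinol 10 (not isolated)
Conditions: MeLi, CeCl3, THF, −78 °C; then 1 M HCl, THF, −78 → 0 °C → rt
Reagents that add atoms: methyllithium, [Li]C
Why: Stork–Danheiser-type sequence in which the non-basic organocerium should add 1,2 to the hindered ketone without touching the primary iodide, and acid hydrolysis of the silyl enol ether with loss of water from the tertiary carbinol (quenched cold so that the alkoxide does not displace the iodide) gives the transposed 3-methyl enone; neither stereocentre is enolisable.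

**Step 5**
Reactants: 12 pent-3-yn-1-ol
Product: 13 5-iodopent-2-yne
Conditions: I2, PPh3, imidazole, CH2Cl2, 0 °C → rt
Reagents that add atoms: iodine, II
Why: Appel-type iodination of a primary alcohol by SN2 displacement of the alkoxyphosphonium ion.

**Step 6**
Reactants: 13 5-iodopent-2-yne
Product: 14 pent-3-yn-1-ylzinc iodide (titrated THF solution containing LiCl; kept under argon as a stock solution for steps 7 and 9)
Conditions: Zn dust (activated), LiCl, THF, 40 °C; solution decanted from excess Zn and titrated against I2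
Reagents that add atoms: zinc, [Zn]
Why: Direct oxidative insertion of zinc into a primary alkyl iodide, accelerated by LiCl, should give a storable alkylzinc halide solution in which the internal alkyne is inert.

**Step 7**
Reactants: 14 pent-3-yn-1-ylzinc iodide; 15 4-bromofuran-2(5H)-one
Product: 16 4-(pent-3-yn-1-yl)furan-2(5H)-one
Conditions: 14 (1.2 equiv, THF solution), 15, Pd(PPh3)4 (5 mol %), THF, 25 → 50 °C
Reagents that add atoms: none
Why: Negishi coupling of the alkylzinc with the electron-poor alkenyl bromide should install the butenolide, the internal alkyne and the lactone being inert to the organozinc.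

**Step 8**
Reactants: 16 4-(pent-3-yn-1-yl)furan-2(5H)-one
Product: 18 4-[(3E)-4-iodopent-3-en-1-yl]furan-2(5H)-one, via alkenylzirconocene chloride 17 (not isolated)
Conditions: Cp2Zr(H)Cl (bis(cyclopentadienyl)zirconium chloride hydride, 1.5 equiv), THF, 25 → 40 °C; then I2, THF, −78 → 0 °C
Reagents that add atoms: iodine, II
Why: Hydrozirconation is a syn addition that, after equilibration with a small excess of hydride, should place zirconium on the less hindered methyl-bearing alkyne carbon, and iodinolysis with retention gives the E-2-iodoalkene; the alkyne is expected to react faster than the lactone.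

**Step 9**
Reactants: 18 4-[(3E)-4-iodopent-3-en-1-yl]furan-2(5H)-one; 14 pent-3-yn-1-ylzinc iodide
Product: 19 4-[(3E)-4-methylnon-3-en-7-yn-1-yl]furan-2(5H)-one
Conditions: 14 (1.3 equiv, THF solution from step 6), 18, Pd(PPh3)4 (5 mol %), THF, 25 → 45 °C
Reagents that add atoms: none
Why: Negishi sp3–sp2 coupling should proceed with retention of the alkenyl iodide geometry, which fixes the first E-trisubstituted alkene and brings in the next masked iodoalkene as an alkyne.

**Step 10**
Reactants: 19 4-[(3E)-4-methylnon-3-en-7-yn-1-yl]furan-2(5H)-one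
Product: 21 4-[(3E,7E)-8-iodo-4-methylnona-3,7-dien-1-yl]furan-2(5H)-one, via alkenylzirconocene chloride 20 (not isolated)
Conditions: Cp2Zr(H)Cl (1.5 equiv), THF, 25 → 40 °C; then I2, THF, −78 → 0 °C
Reagents that add atoms: iodine, II
Why: The same syn-hydrozirconation–iodination should convert the methyl alkyne into the E-2-iodoalkene, the trisubstituted alkene being too hindered to react with the zirconium hydride.

**Step 11**
Reactants: 11 (4R,5R)-4-(2-iodoethyl)-3,4,5-trimethylcyclohex-2-en-1-one; 21 4-[(3E,7E)-8-iodo-4-methylnona-3,7-dien-1-yl]furan-2(5H)-one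
Product: 23 cyclolinteinone, via alkylzinc iodide 22 (not isolated)
Conditions: 11, Zn dust, LiCl, THF, 35 °C; then 21, Pd(PPh3)4 (5 mol %), THF, 25 → 45 °C
Reagents that add atoms: none
Why: Zinc should insert into the primary iodide without affecting the enone, and Negishi sp3–sp2 coupling with retention of the E-iodoalkene geometry completes the skeleton, leaving enone, butenolide and both stereocentres untouched.

**Compound list**
1 | (3E)-pent-3-en-2-one | C/C=C/C(C)=O | starting material
2 | 3-methyloxolan-2-one (α-methyl-γ-butyrolactone, racemic) | CC1CCOC1=O | starting material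
3 | lithium (3E)-penta-1,3-dien-2-olate | C=C(O[Li])/C=C/C | intermediate
4 | (3E)-1-(2-hydroxy-3-methyloxolan-2-yl)pent-3-en-2-one (lactol, diastereomer mixture) | C/C=C/C(=O)CC1(O)OCCC1C | intermediate
5 | (3E)-1-(3-methyloxolan-2-ylidene)pent-3-en-2-one (racemic, enol ether isomers) | C/C=C/C(=O)C=C1OCCC1C | intermediate
6 | cesium (1E,3E)-1-(3-methyl-4,5-dihydrofuran-2-yl)penta-1,3-dien-2-olate (the 3-oxidohexatriene; ion-paired with the catalyst cation in solution) | C/C=C/C([O-])=C\C1=C(C)CCO1.[Cs+] | intermediate
7 | (3aR,4R)-3a,4-dimethyl-2,3,3a,4-tetrahydro-1-benzofuran-6(5H)-one | O=C1C=C2OCC[C@]2(C)[C@H](C)C1 | intermediate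
8 | (3aR,4R)-6-[(tert-butyldimethylsilyl)oxy]-3a,4-dimethyl-3,3a,4,5-tetrahydro-2H-1-benzofuran-1-ium trifluoromethanesulfonate | C[Si](C)(C(C)(C)C)OC1=CC2=[O+]CC[C@]2(C)[C@H](C)C1.[O-]S(=O)(=O)C(F)(F)F | intermediate
9 | (5R,6R)-3-[(tert-butyldimethylsilyl)oxy]-6-(2-iodoethyl)-5,6-dimethylcyclohex-2-en-1-one | O=C1C=C(O[Si](C)(C)C(C)(C)C)C[C@@H](C)[C@@]1(C)CCI | intermediate
10 | (5R,6R)-3-[(tert-butyldimethylsilyl)oxy]-6-(2-iodoethyl)-1,5,6-trimethylcyclohex-2-en-1-ol (C1 epimers, formed as its cerium alkoxide) | CC1(O)C=C(O[Si](C)(C)C(C)(C)C)C[C@@H](C)[C@@]1(C)CCI | intermediate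
11 | (4R,5R)-4-(2-iodoethyl)-3,4,5-trimethylcyclohex-2-en-1-one | CC1=CC(=O)C[C@@H](C)[C@@]1(C)CCI | intermediate
12 | pent-3-yn-1-ol | CC#CCCO | starting material
13 | 5-iodopent-2-yne | CC#CCCI | intermediate
14 | pent-3-yn-1-ylzinc iodide (THF solution with LiCl) | CC#CCC[Zn]I | intermediate
15 | 4-bromofuran-2(5H)-one | BrC1=CC(=O)OC1 | starting material
16 | 4-(pent-3-yn-1-yl)furan-2(5H)-one | CC#CCCC1=CC(=O)OC1 | intermediate
17 | chloridobis(cyclopentadienyl)[(2E)-5-(5-oxo-2,5-dihydrofuran-3-yl)pent-2-en-2-yl]zirconium | C/C(=C\CCC1=CC(=O)OC1)[Zr](Cl)(C1C=CC=C1)C1C=CC=C1 | intermediate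
18 | 4-[(3E)-4-iodopent-3-en-1-yl]furan-2(5H)-one | I/C(C)=C/CCC1=CC(=O)OC1 | intermediate
19 | 4-[(3E)-4-methylnon-3-en-7-yn-1-yl]furan-2(5H)-one | CC#CCC/C(C)=C/CCC1=CC(=O)OC1 | intermediate
20 | chloridobis(cyclopentadienyl)[(2E,6E)-6-methyl-9-(5-oxo-2,5-dihydrofuran-3-yl)nona-2,6-dien-2-yl]zirconium | C/C(=C\CC/C(C)=C/CCC1=CC(=O)OC1)[Zr](Cl)(C1C=CC=C1)C1C=CC=C1 | intermediate
21 | 4-[(3E,7E)-8-iodo-4-methylnona-3,7-dien-1-yl]furan-2(5H)-one | I/C(C)=C/CC/C(C)=C/CCC1=CC(=O)OC1 | intermediate
22 | iodido{2-[(1R,6R)-1,2,6-trimethyl-4-oxocyclohex-2-en-1-yl]ethyl}zinc | CC1=CC(=O)C[C@@H](C)[C@@]1(C)CC[Zn]I | intermediate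
23 | cyclolinteinone, 4-{(3E,7E)-4,8-dimethyl-10-[(1R,6R)-1,2,6-trimethyl-4-oxocyclohex-2-en-1-yl]deca-3,7-dien-1-yl}furan-2(5H)-one | CC1=CC(=O)C[C@@H](C)[C@@]1(C)CC/C(C)=C/CC/C(C)=C/CCC1=CC(=O)OC1 | target

**Step count and risks**
Total step count: 11. Longest linear sequence: 7 steps (steps 5 to 11, from 12); the ring branch is 5 steps (steps 1 to 4 and 11).

Steps most likely to fail:

1. Step 2. The chiral cation may not discriminate well enough between the two enantiomeric disrotatory transition states in a loose ion pair, and closure at the fully substituted terminus may be slow enough for an unselective background path to compete. Fallback with known chemistry, using substrate control from the chiral pool; it sets out from 1 (as its dienolate 3) and comes back at 7. Commercial (R)-5-[(trityloxy)methyl]oxolan-2-one is α-methylated (LDA, MeI, THF, −78 °C) to (5R)-3-methyl-5-[(trityloxy)methyl]oxolan-2-one F1. Addition of 3 and dehydration (PPTS, 4 Å MS) as in step 1 should give (3E)-1-{(5R)-3-methyl-5-[(trityloxy)methyl]oxolan-2-ylidene}pent-3-en-2-one F2. An achiral base (KOt-Bu, THF, −78 → 0 °C) then triggers the oxyanion-accelerated closure of known type, and the new bond should form anti to the trityloxymethyl group, as in alkylations of γ-substituted butyrolactone enolates, to give (2R,3aR,4R)-3a,4-dimethyl-2-[(trityloxy)methyl]-2,3,3a,4-tetrahydro-1-benzofuran-6(5H)-one F3. Aqueous AcOH removes the trityl group to give (2R,3aR,4R)-2-(hydroxymethyl)-3a,4-dimethyl-2,3,3a,4-tetrahydro-1-benzofuran-6(5H)-one F4, and TEMPO/PhI(OAc)2 in aqueous MeCN gives (2R,3aR,4R)-3a,4-dimethyl-6-oxo-2,3,3a,4,5,6-hexahydro-1-benzofuran-2-carboxylic acid F5. DCC coupling with N-hydroxypyridine-2-thione gives 2-thioxopyridin-1(2H)-yl (2R,3aR,4R)-3a,4-dimethyl-6-oxo-2,3,3a,4,5,6-hexahydro-1-benzofuran-2-carboxylate F6, whose photolysis with t-BuSH (Barton decarboxylation) removes the auxiliary carbon and returns 7.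

2. Step 3. The opened product may re-close by O-alkylation of the vinylogous ester oxygen on the primary iodide, and the silyl enol ether may be lost on handling. The fallback sets out from 7 and comes back at 11, separating ring opening from enol ether transposition. HBr in AcOH should open the oxolane at the O–CH2 carbon (as in the opening of butyrolactone to 4-bromobutanoic acid) to give (4R,5R)-4-(2-bromoethyl)-4,5-dimethylcyclohexane-1,3-dione F7. Isobutanol with TsOH in benzene under water removal should etherify the carbonyl remote from the quaternary carbon to give (5R,6R)-6-(2-bromoethyl)-5,6-dimethyl-3-(2-methylpropoxy)cyclohex-2-en-1-one F8. MeLi/CeCl3 followed by aqueous HCl gives (4R,5R)-4-(2-bromoethyl)-3,4,5-trimethylcyclohex-2-en-1-one F9, and Finkelstein exchange (NaI, acetone) gives 11.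

3. Step 8 (the same hazard recurs in step 10). The zirconium hydride may reduce the unsaturated lactone in competition with the alkyne, and zirconium may not migrate fully to the methyl-bearing carbon. The fallback sets out from 14 and comes back at 21, carrying the lactone as a 3-furyl group that is inert to the hydride. Negishi coupling of 14 with 3-bromofuran gives 3-(pent-3-yn-1-yl)furan F10, and hydrozirconation–iodination gives 3-[(3E)-4-iodopent-3-en-1-yl]furan F11. Negishi coupling with 14 gives 3-[(3E)-4-methylnon-3-en-7-yn-1-yl]furan F12, and a second hydrozirconation–iodination gives 3-[(3E,7E)-8-iodo-4-methylnona-3,7-dien-1-yl]furan F13. Photo-oxygenation in the presence of a hindered amine (O2, hν, rose bengal, i-Pr2NEt, CH2Cl2, −78 °C) should give 5-hydroxy-4-[(3E,7E)-8-iodo-4-methylnona-3,7-dien-1-yl]furan-2(5H)-one F14, and NaBH4 reduction with relactonisation gives 21.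

**Further compounds**
F1 | step 2 | (5R)-3-methyl-5-[(trityloxy)methyl]oxolan-2-one (C3 epimers) | O=C1O[C@@H](COC(c2ccccc2)(c2ccccc2)c2ccccc2)CC1C
F2 | step 2 | (3E)-1-{(5R)-3-methyl-5-[(trityloxy)methyl]oxolan-2-ylidene}pent-3-en-2-one | C/C=C/C(=O)C=C1O[C@@H](COC(c2ccccc2)(c2ccccc2)c2ccccc2)CC1C
F3 | step 2 | (2R,3aR,4R)-3a,4-dimethyl-2-[(trityloxy)methyl]-2,3,3a,4-tetrahydro-1-benzofuran-6(5H)-one | O=C1C=C2O[C@@H](COC(c3ccccc3)(c3ccccc3)c3ccccc3)C[C@]2(C)[C@H](C)C1
F4 | step 2 | (2R,3aR,4R)-2-(hydroxymethyl)-3a,4-dimethyl-2,3,3a,4-tetrahydro-1-benzofuran-6(5H)-one | O=C1C=C2O[C@@H](CO)C[C@]2(C)[C@H](C)C1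
F5 | step 2 | (2R,3aR,4R)-3a,4-dimethyl-6-oxo-2,3,3a,4,5,6-hexahydro-1-benzofuran-2-carboxylic acid | O=C1C=C2O[C@@H](C(=O)O)C[C@]2(C)[C@H](C)C1
F6 | step 2 | 2-thioxopyridin-1(2H)-yl (2R,3aR,4R)-3a,4-dimethyl-6-oxo-2,3,3a,4,5,6-hexahydro-1-benzofuran-2-carboxylate | O=C1C=C2O[C@@H](C(=O)ON3C=CC=CC3=S)C[C@]2(C)[C@H](C)C1
F7 | step 3 | (4R,5R)-4-(2-bromoethyl)-4,5-dimethylcyclohexane-1,3-dione | O=C1CC(=O)C[C@@H](C)[C@@]1(C)CCBr
F8 | step 3 | (5R,6R)-6-(2-bromoethyl)-5,6-dimethyl-3-(2-methylpropoxy)cyclohex-2-en-1-one | O=C1C=C(OCC(C)C)C[C@@H](C)[C@@]1(C)CCBr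
F9 | step 3 | (4R,5R)-4-(2-bromoethyl)-3,4,5-trimethylcyclohex-2-en-1-one | CC1=CC(=O)C[C@@H](C)[C@@]1(C)CCBr
F10 | step 8 | 3-(pent-3-yn-1-yl)furan | CC#CCCc1ccoc1
F11 | step 8 | 3-[(3E)-4-iodopent-3-en-1-yl]furan | I/C(C)=C/CCc1ccoc1
F12 | step 8 | 3-[(3E)-4-methylnon-3-en-7-yn-1-yl]furan | CC#CCC/C(C)=C/CCc1ccoc1
F13 | step 8 | 3-[(3E,7E)-8-iodo-4-methylnona-3,7-dien-1-yl]furan | I/C(C)=C/CC/C(C)=C/CCc1ccoc1
F14 | step 8 | 5-hydroxy-4-[(3E,7E)-8-iodo-4-methylnona-3,7-dien-1-yl]furan-2(5H)-one | I/C(C)=C/CC/C(C)=C/CCC1=CC(=O)OC1O
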